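Everything rests on growing the left carbocycle onto the finished lactone half instead of joining two arenes. Ring C4a–C5–C6–C7–C8–C8a is a 2-alkylresorcinol. C7, which bears the C9 methylene, lies between the oxygenated carbons C6 and C8, and this is the pattern a vinylketene/1-alkoxyalkyne benzannulation leaves behind. One thermal operation unites two partners. The first is a 3-alkyl-4-methylcyclobutenone holding the C3/C4 diad as a silyl ether. The second is the dihydroisocoumarin carrying a 3-methoxyprop-2-ynyl group on C7'. The reaction forms C6–C7 and C8–C8a, remakes C5–C6 and leaves C8a–H as the only open ring position. Formylation there, then one boron trichloride/acid operation, frees the oxygens and closes the pyran to the quinone methide.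

Key step: step 15

**Remarks and assumptions**
- **Numbering:** isochromane numbering (C1, O2, C3, C4, C4a, C5–C8, C8a). Unprimed atoms belong to the quinone-methide (left) half and primed atoms to the lactone (right) half. C9 is the bridging CH2.
- **Configuration:** the target SMILES reads 3R,4S,3'R,4'S. It is drawn as the C8-oxo/C6-hydroxy tautomer.
- **Assumption on step 9:** the facial sense is assigned by analogy with (E)-2-phenylbut-2-ene and 1-phenylcyclopentene. There, the reagent from (+)-α-pinene gives the S carbinol, so the (−)-α-pinene reagent is used here. Both antipodes are available.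
- **C9 and the C5' methyl:** arene 14 carries neither group.
  - C9 is put on by directed lithiation while the ring is still open (step 8). No electrophilic halomethylation is needed, so no diarylmethane can form.
  - The C5' methyl comes from the second bromine of a symmetric dibromide (steps 10–12).
- **Acetylide delivery:** the methoxyacetylide is delivered as a neutral stannane. The lactone therefore never meets an organolithium, an amine or an alkoxide.
- **Order of the end game:** C1 is introduced before the Lewis acid step. Once freed, the C3 oxygen is caught by the aldehyde in a six-membered ring, so it cannot leave with aryl participation. A phenonium ion from this threo 3-aryl-2-butyl unit would scramble the left diad.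

Step 1
Reactants: 1 methyl (R)-3-hydroxybutanoate
Product: 3 methyl (2R,3R)-3-hydroxy-2-methylbutanoate, via dilithio alkoxide enolate 2 (not isolated)
Conditions: LDA (2.2 equiv), THF, −78 → −20 °C; MeI, DMPU, −78 → 0 °C; then H2O
Reagents that add atoms: iodomethane, CI
Why: Fráter–Seebach alkylation, in which the lithium-chelated dianion 2 is methylated on the face away from the C3 methyl group, so the new centre (future C4) is set anti to the resident 3R carbinol (future C3).

Step 2
Reactants: 3 methyl (2R,3R)-3-hydroxy-2-methylbutanoate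
Product: 4 methyl (2R,3R)-3-(tert-butyldimethylsilyloxy)-2-methylbutanoate
Conditions: TBSCl, imidazole, DMF, rt
Reagents that add atoms: tert-butyldimethylsilyl chloride, CC(C)(C)[Si](C)(C)Cl
Why: Standard silylation of a secondary alcohol, giving an ether that should tolerate hydride, carbonate, the buffered triflate medium of step 5 and neutral heating, with neither stereocentre touched.

Step 3
Reactants: 4 methyl (2R,3R)-3-(tert-butyldimethylsilyloxy)-2-methylbutanoate
Product: 5 (2R,3R)-3-(tert-butyldimethylsilyloxy)-2-methylbutanal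
Conditions: DIBAL-H (1.1 equiv), CH2Cl2, −78 °C; Rochelle salt
Reagents that add atoms: none
Why: Low-temperature DIBAL-H reduction of an α-branched β-silyloxy methyl ester stops at the aldehyde level, and the aldehyde is carried on without chromatography so that C2 is not epimerised.

Step 4
Reactants: 5 (2R,3R)-3-(tert-butyldimethylsilyloxy)-2-methylbutanal
Product: 6 (3S,4R)-4-(tert-butyldimethylsilyloxy)-3-methylpent-1-yne
Conditions: dimethyl (1-diazo-2-oxopropyl)phosphonate, K2CO3, MeOH, 0 °C → rt
Reagents that add atoms: dimethyl (1-diazo-2-oxopropyl)phosphonate, CC(=O)C(=[N+]=[N-])P(=O)(OC)OC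
Why: Seyferth–Gilbert homologation in the Ohira–Bestmann variant converts α-chiral aldehydes into terminal alkynes under carbonate conditions mild enough to keep the α-centre (R becomes S only through the change in CIP ranking).

Step 5
Reactants: 6 (3S,4R)-4-(tert-butyldimethylsilyloxy)-3-methylpent-1-yne + 7 N,N-dimethylpropanamide
Product: 10 4-methyl-3-[(2S,3R)-3-(tert-butyldimethylsilyloxy)butan-2-yl]cyclobut-2-en-1-one (both C4 epimers), via keteniminium triflate 8 (not isolated), via cyclobuteniminium triflate 9 (not isolated)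
Conditions: 7 (2 equiv), Tf2O, 2,4,6-collidine, CH2Cl2, reflux; then H2O, rt
Reagents that add atoms: water, O
Why: Keteniminium–alkyne [2+2] cycloaddition, in which the electrophilic central carbon of 8 bonds to the terminal alkyne carbon and the methyl-bearing carbon to the internal one, so hydrolysis of 9 gives the 3-alkyl-4-methyl regioisomer, and the new ring centre needs no control because step 15 erases it.

Step 6
Reactants: 11 chloroacetaldehyde dimethyl acetal
Product: 13 tributyl(methoxyethynyl)stannane, via lithium methoxyacetylide 12 (not isolated)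
Conditions: LiNEt2 (3.1 equiv), THF, 0 °C; Bu3SnCl, −78 °C → rt; distillation
Reagents that add atoms: tributyltin chloride, CCCC[Sn](Cl)(CCCC)CCCC
Why: Double β-elimination (methanol, then HCl) and deprotonation of the chloroacetal give the alkoxyacetylide, and stannylation turns it into a distillable, non-basic alkynyl donor free of amine and alkoxide.

Step 7
Reactants: 14 1-bromo-3,5-dimethoxybenzene + 15 potassium (Z)-but-2-en-2-yltrifluoroborate
Product: 16 (E)-1-(but-2-en-2-yl)-3,5-dimethoxybenzene
Conditions: PdCl2(dppf)·CH2Cl2 (3 mol %), Cs2CO3, THF/H2O, 70 °C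
Reagents that add atoms: none
Why: Suzuki–Miyaura coupling of an alkenyltrifluoroborate proceeds with retention of alkene geometry, so the borate with cis methyl groups gives the (E)-2-arylbut-2-ene that step 9 requires.

Step 8
Reactants: 16 (E)-1-(but-2-en-2-yl)-3,5-dimethoxybenzene
Product: 18 (E)-5-(but-2-en-2-yl)-1,3-dimethoxy-2-(methoxymethyl)benzene, via aryllithium 17 (not isolated)
Conditions: n-BuLi, THF, 0 °C → rt; MOMCl, −78 °C → rt
Reagents that add atoms: chloromethyl methyl ether, COCCl
Why: Directed ortho-metalation occurs at the carbon flanked by both methoxy groups (future C7'), and alkylation of 17 installs C9 as a robust benzylic methyl ether.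

Step 9
Reactants: 18 (E)-5-(but-2-en-2-yl)-1,3-dimethoxy-2-(methoxymethyl)benzene
Product: 20 (2R,3S)-3-[3,5-dimethoxy-4-(methoxymethyl)phenyl]butan-2-ol, via isopinocampheyl(alkyl)borane 19 (not isolated)
Conditions: (IpcBH2)2·TMEDA [(−)-α-pinene series], BF3·OEt2, Et2O, rt, filter; 18, −25 °C; NaOH, 30 % H2O2, 0 °C → rt
Reagents that add atoms: hydrogen peroxide, OO
Why: Reagent-controlled asymmetric hydroboration of an aryl-substituted trisubstituted alkene, in which syn addition of H (benzylic carbon) and B across the (E)-alkene fixes the relative configuration, the pinene-derived borane selects the face leading to 2R,3S (future C3'/C4'), and oxidation retains configuration at carbon.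

Step 10
Reactants: 20 (2R,3S)-3-[3,5-dimethoxy-4-(methoxymethyl)phenyl]butan-2-ol
Product: 21 (2R,3S)-3-[2,6-dibromo-3,5-dimethoxy-4-(methoxymethyl)phenyl]butan-2-ol
Conditions: NBS (2.05 equiv), MeCN, 0 °C → rt, dark
Reagents that add atoms: N-bromosuccinimide, O=C1CCC(=O)N1Br
Why: Electrophilic aromatic bromination, in which the only two ring C–H positions are equivalent and each lies para to one methoxy group and ortho to the other, so a single dibromide should result.

Step 11
Reactants: 21 (2R,3S)-3-[2,6-dibromo-3,5-dimethoxy-4-(methoxymethyl)phenyl]butan-2-ol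
Product: 22 (3R,4S)-5-bromo-6,8-dimethoxy-7-(methoxymethyl)-3,4-dimethylisochroman-1-one
Conditions: Pd(OAc)2 (5 mol %), Xantphos, CO (1–3 bar), Et3N, toluene, 100 °C
Reagents that add atoms: carbon monoxide, [C-]#[O+]
Why: Palladium-catalysed carbonylative lactonisation, in which oxidative addition into either equivalent C–Br bond, CO insertion and capture by the tethered alcohol close the six-membered lactone without touching the carbinol C–O bond, while the second bromide has no internal nucleophile and stays.

Step 12
Reactants: 22 (3R,4S)-5-bromo-6,8-dimethoxy-7-(methoxymethyl)-3,4-dimethylisochroman-1-one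
Product: 23 (3R,4S)-6,8-dimethoxy-7-(methoxymethyl)-3,4,5-trimethylisochroman-1-one
Conditions: MeZnCl (2 equiv), Pd-PEPPSI-IPr (3 mol %), THF, 60 °C
Reagents that add atoms: methylzinc chloride, C[Zn]Cl
Why: Negishi methylation with a bulky carbene–palladium catalyst handles di-ortho-substituted aryl bromides and leaves the lactone alone, which supplies the C5' methyl group.

Step 13
Reactants: 23 (3R,4S)-6,8-dimethoxy-7-(methoxymethyl)-3,4,5-trimethylisochroman-1-one
Product: 24 (3R,4S)-7-(bromomethyl)-6,8-dimethoxy-3,4,5-trimethylisochroman-1-one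
Conditions: HBr (33 % in AcOH), CH2Cl2, 0 °C; used without storage
Reagents that add atoms: hydrogen bromide, Br
Why: Acid cleavage of an electron-rich benzylic methyl ether (SN1 through a cation flanked by two methoxy groups) gives the bromide, and because every ring position is occupied the cation cannot alkylate a second arene.

Step 14
Reactants: 24 (3R,4S)-7-(bromomethyl)-6,8-dimethoxy-3,4,5-trimethylisochroman-1-one + 13 tributyl(methoxyethynyl)stannane
Product: 25 (3R,4S)-6,8-dimethoxy-7-(3-methoxyprop-2-yn-1-yl)-3,4,5-trimethylisochroman-1-one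
Conditions: Pd2(dba)3 (2.5 mol %), P(2-furyl)3, THF, 50 °C; aq. KF; Et3N-deactivated silica
Reagents that add atoms: none
Why: Stille coupling of a benzylic bromide with an alkynylstannane (the fastest-transferring tin ligand) forms C9–C(sp) under neutral conditions, so neither the lactone nor the base-sensitive propargylic CH2 is put at risk.

Step 15
Reactants: 25 (3R,4S)-6,8-dimethoxy-7-(3-methoxyprop-2-yn-1-yl)-3,4,5-trimethylisochroman-1-one + 10 4-methyl-3-[(2S,3R)-3-(tert-butyldimethylsilyloxy)butan-2-yl]cyclobut-2-en-1-one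
Product: 30 (3R,4S)-7-({4-[(2S,3R)-3-(tert-butyldimethylsilyloxy)butan-2-yl]-2-hydroxy-6-methoxy-3-methylphenyl}methyl)-6,8-dimethoxy-3,4,5-trimethylisochroman-1-one, via vinylketene 26 (not isolated), via vinylcyclobutenone 27 (not isolated), via dienylketene 28 (not isolated), via cyclohexadienone 29 (not isolated)
Conditions: 10 (1.5 equiv), degassed toluene, sealed base-washed tube, 80 °C, then 120 °C
Reagents that add atoms: none
Why: Danheiser benzannulation: cyclobutenone 10 opens by 4π electrocyclic cleavage of C5–C6 (methyl turning outward) to vinylketene 26, whose carbonyl carbon (C6) is attacked by the nucleophilic, oxygen-remote alkyne carbon (C7) while the ketene α-carbon (C8a) closes onto the oxygen-bearing carbon (C8), a polarised [2+2] that gives 27. Further heating opens 27 reversibly (4π) to dienylketene 28, and only the isomer with C4a and C7 cis on C8=C8a can react on. The benzene ring is closed by 6π disrotatory electrocyclisation between C5 and C6 to dienone 29, which tautomerises to phenol 30. No stereocentre is created, since the ring centre of 10 and the transient centres at C8a and C5 all end up sp2, and both stereodiads, the lactone and the silyl ether are spectators under neutral thermal conditions. The one selectivity needed is the orientation of the [2+2], and the methoxy group secures it by making C7 the nucleophilic terminus, which places C9 between O6 and O8 and leaves C8a–H free. The closest known cases are benzannulations of 3-alkyl-4-methylcyclobutenones with 1-methoxyalk-1-ynes that bear an activated propargylic CH2, and a methoxy group has no β-hydrogen, so retro-ene loss of the ynol ether is excluded.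

Step 16
Reactants: 30 benzannulation product (phenol, C8a–H)
Product: 32 (3R,4S)-7-({4-[(2S,3R)-3-(tert-butyldimethylsilyloxy)butan-2-yl]-5-formyl-2-hydroxy-6-methoxy-3-methylphenyl}methyl)-6,8-dimethoxy-3,4,5-trimethylisochroman-1-one, via aryl iminium chloride 31 (not isolated)
Conditions: POCl3 (2 equiv), DMF, 0 → 40 °C; then aq. NaOAc, rt
Reagents that add atoms: N,N-dimethylformamide, CN(C)C=O; water, O
Why: Vilsmeier–Haack formylation can strike only C8a, the single aromatic C–H of the molecule, which is para to the free O6 hydroxyl and ortho to the O8 methoxy group, and the non-protic medium spares the silyl ether and the diarylmethane.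

Step 17
Reactants: 32 aldehyde (C8a–CHO)
Product: 35 dicitrinone G, via hydroxy aldehyde 33 (not isolated), via lactol 34 (not isolated)
Conditions: BCl3 (10 equiv), CH2Cl2, −78 °C → rt; then THF/2 M aq. HCl, rt
Reagents that add atoms: none
Why: Boron trichloride cleaves aryl methyl ethers that are chelated to an ortho carbonyl (O8, O8') or crowded by two ortho substituents (O6'), the acid stage removes what is left of the silyl ether, and the freed C3 hydroxyl of 33 adds to the neighbouring aldehyde (34) and loses water to give the quinone methide with C3 and C4 unchanged.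

**Compound list**
1 | methyl (R)-3-hydroxybutanoate | C[C@@H](O)CC(=O)OC | starting material
2 | dilithio alkoxide enolate of 1 | C[C@@H]([O-])/C=C(\[O-])OC.[Li+].[Li+] | intermediate
3 | methyl (2R,3R)-3-hydroxy-2-methylbutanoate | C[C@@H](O)[C@@H](C)C(=O)OC | intermediate
4 | methyl (2R,3R)-3-(tert-butyldimethylsilyloxy)-2-methylbutanoate | C[C@@H](O[Si](C)(C)C(C)(C)C)[C@@H](C)C(=O)OC | intermediate
5 | (2R,3R)-3-(tert-butyldimethylsilyloxy)-2-methylbutanal | C[C@@H](O[Si](C)(C)C(C)(C)C)[C@@H](C)C=O | intermediate
6 | (3S,4R)-4-(tert-butyldimethylsilyloxy)-3-methylpent-1-yne | C[C@@H](O[Si](C)(C)C(C)(C)C)[C@@H](C)C#C | intermediate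
7 | N,N-dimethylpropanamide | CCC(=O)N(C)C | starting material
8 | N,N-dimethyl(prop-1-en-1-ylidene)ammonium triflate (keteniminium) | CC=C=[N+](C)C.[O-]S(=O)(=O)C(F)(F)F | intermediate
9 | cyclobuteniminium triflate from 6 and 8 | CC1C(=[N+](C)C)C=C1[C@H](C)[C@@H](C)O[Si](C)(C)C(C)(C)C.[O-]S(=O)(=O)C(F)(F)F | intermediate
10 | 4-methyl-3-[(2S,3R)-3-(tert-butyldimethylsilyloxy)butan-2-yl]cyclobut-2-en-1-one (C4 epimers) | CC1C(=O)C=C1[C@H](C)[C@@H](C)O[Si](C)(C)C(C)(C)C | intermediate
11 | chloroacetaldehyde dimethyl acetal | COC(CCl)OC | starting material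
12 | lithium methoxyacetylide | [Li]C#COC | intermediate
13 | tributyl(methoxyethynyl)stannane | CCCC[Sn](CCCC)(CCCC)C#COC | intermediate
14 | 1-bromo-3,5-dimethoxybenzene | COc1cc(Br)cc(OC)c1 | starting material
15 | potassium (Z)-but-2-en-2-yltrifluoroborate | C/C=C(\C)[B-](F)(F)F.[K+] | starting material
16 | (E)-1-(but-2-en-2-yl)-3,5-dimethoxybenzene | C/C=C(\C)c1cc(OC)cc(OC)c1 | intermediate
17 | 4-[(E)-but-2-en-2-yl]-2,6-dimethoxyphenyllithium | C/C=C(\C)c1cc(OC)c([Li])c(OC)c1 | intermediate
18 | (E)-5-(but-2-en-2-yl)-1,3-dimethoxy-2-(methoxymethyl)benzene | C/C=C(\C)c1cc(OC)c(COC)c(OC)c1 | intermediate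
19 | isopinocampheyl[(2R,3R)-3-arylbutan-2-yl]borane | C[C@@H]1[C@@H](B[C@H](C)[C@@H](C)c3cc(OC)c(COC)c(OC)c3)C[C@H]2C[C@@H]1C2(C)C | intermediate
20 | (2R,3S)-3-[3,5-dimethoxy-4-(methoxymethyl)phenyl]butan-2-ol | C[C@@H](O)[C@@H](C)c1cc(OC)c(COC)c(OC)c1 | intermediate
21 | (2R,3S)-3-[2,6-dibromo-3,5-dimethoxy-4-(methoxymethyl)phenyl]butan-2-ol | C[C@@H](O)[C@@H](C)c1c(Br)c(OC)c(COC)c(OC)c1Br | intermediate
22 | (3R,4S)-5-bromo-6,8-dimethoxy-7-(methoxymethyl)-3,4-dimethylisochroman-1-one | COCc1c(OC)c(Br)c2c(c1OC)C(=O)O[C@H](C)[C@H]2C | intermediate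
23 | (3R,4S)-6,8-dimethoxy-7-(methoxymethyl)-3,4,5-trimethylisochroman-1-one | COCc1c(OC)c(C)c2c(c1OC)C(=O)O[C@H](C)[C@H]2C | intermediate
24 | (3R,4S)-7-(bromomethyl)-6,8-dimethoxy-3,4,5-trimethylisochroman-1-one | BrCc1c(OC)c(C)c2c(c1OC)C(=O)O[C@H](C)[C@H]2C | intermediate
25 | (3R,4S)-6,8-dimethoxy-7-(3-methoxyprop-2-yn-1-yl)-3,4,5-trimethylisochroman-1-one | COC#CCc1c(OC)c(C)c2c(c1OC)C(=O)O[C@H](C)[C@H]2C | intermediate
26 | (E)-vinylketene from 10 | C/C=C(/C=C=O)[C@H](C)[C@@H](C)O[Si](C)(C)C(C)(C)C | intermediate
27 | 4-alkenyl-3-methoxy-2-(arylmethyl)cyclobut-2-enone (C8a epimers) | COC1=C(Cc2c(OC)c(C)c3c(c2OC)C(=O)O[C@H](C)[C@H]3C)C(=O)C1/C(=C/C)[C@H](C)[C@@H](C)O[Si](C)(C)C(C)(C)C | intermediate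
28 | dienylketene | O=C=C(Cc1c(OC)c(C)c2c(c1OC)C(=O)O[C@H](C)[C@H]2C)/C(OC)=C\C(=C\C)[C@H](C)[C@@H](C)O[Si](C)(C)C(C)(C)C | intermediate
29 | cyclohexa-2,4-dienone (keto tautomer of 30) | CC1C(=O)C(Cc2c(OC)c(C)c3c(c2OC)C(=O)O[C@H](C)[C@H]3C)=C(OC)C=C1[C@H](C)[C@@H](C)O[Si](C)(C)C(C)(C)C | intermediate
30 | left resorcinol monomethyl ether joined through C9 to the lactone half | Cc1c(O)c(Cc2c(OC)c(C)c3c(c2OC)C(=O)O[C@H](C)[C@H]3C)c(OC)cc1[C@H](C)[C@@H](C)O[Si](C)(C)C(C)(C)C | intermediate
31 | C8a dimethyliminium chloride of 30 | Cc1c(O)c(Cc2c(OC)c(C)c3c(c2OC)C(=O)O[C@H](C)[C@H]3C)c(OC)c(C=[N+](C)C)c1[C@H](C)[C@@H](C)O[Si](C)(C)C(C)(C)C.[Cl-] | intermediate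
32 | C8a aldehyde of 30 | Cc1c(O)c(Cc2c(OC)c(C)c3c(c2OC)C(=O)O[C@H](C)[C@H]3C)c(OC)c(C=O)c1[C@H](C)[C@@H](C)O[Si](C)(C)C(C)(C)C | intermediate
33 | fully deprotected hydroxy aldehyde | Cc1c(O)c(Cc2c(O)c(C)c3c(c2O)C(=O)O[C@H](C)[C@H]3C)c(O)c(C=O)c1[C@H](C)[C@@H](C)O | intermediate
34 | lactol (1-hydroxyisochroman, C1 epimers) | OC1O[C@H](C)[C@@H](C)c2c(C)c(O)c(Cc3c(O)c(C)c4c(c3O)C(=O)O[C@H](C)[C@H]4C)c(O)c12 | intermediate
35 | dicitrinone G | CC1=C2C(=CO[C@H](C)[C@H]2C)C(=O)C(Cc2c(O)c(C)c3c(c2O)C(=O)O[C@H](C)[C@H]3C)=C1O | target

**Step count**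
- Total steps: 17.
- Longest linear sequence: 11 steps (14 → 35, steps 7–17).
- The cyclobutenone branch has 5 steps and the stannane branch 1.

**Steps most likely to fail**

1. **Step 15.**
   - What may go wrong:
     - Capture of the vinylketene by the bulky ynol ether may lose out to ketene dimerisation.
     - The ketene may instead acylate the product phenol.
     - The cascade may stall at the vinylcyclobutenone.
   - Fallback (sets out from 16 and 24, comes back at 33): the left ring is taken from the arene pool and C7–C9 is made by cross-coupling.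
     - Alkene 16 is hydroborated and oxidised as in step 9 to (2R,3S)-3-(3,5-dimethoxyphenyl)butan-2-ol F1.
     - One equivalent of NBS gives the 2-bromo alcohol F2, silylation gives the TBS ether F3, and Negishi methylation gives the 2-methyl arene F4.
     - Lithiation between the two methoxy groups and zincation (n-BuLi, then ZnCl2) give the arylzinc chloride F5.
     - Palladium couples F5 with bromide 24 to give the O6-methyl ether of 30, F6.
     - Vilsmeier–Haack formylation at the only free ring carbon gives the O6-methyl ether of 32, F7.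
     - The boron trichloride/acid treatment of step 17, now on four methyl ethers, leads to 33 and on to 35.

2. **Step 17.**
   - What may go wrong: the unchelated methyl ether on O6' may resist cleavage, or long contact of the nascent quinone methide with the Lewis acid may erode it.
   - Fallback (sets out from 30, comes back at 35): the oxygens are freed first and C1 is added last, delivered intramolecularly.
     - BBr3 at −78 → 0 °C, with the silyl ether kept on so that the C3 oxygen is never a boron ester, gives the tetraphenol silyl ether F8.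
     - Aqueous HF in MeCN gives the pentaol F9.
     - Triethyl orthoformate with catalytic HCl forms the mixed orthoester at the C3 hydroxyl, which attacks C8a (oxa-Pictet–Spengler closure at the formate level) and loses ethanol to give 35.

3. **Step 9.**
   - What may go wrong: the facial selectivity of the chiral borane may be too low for a single enantiomer.
   - Fallback (sets out from 18, comes back at 20): the relative configuration is still set by syn hydroboration, and the absolute configuration comes from enzymatic kinetic resolution.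
     - BH3·THF, then NaOH/H2O2, gives the racemic threo alcohol F10.
     - Lipase CAL-B with vinyl acetate acylates the (2R)-enantiomer of this methyl carbinol to the (2R,3S)-acetate F11, which is separated from the unreacted (2S,3R)-alcohol.
     - K2CO3/MeOH returns 20.

**Further compounds**
F1 | step 15 | (2R,3S)-3-(3,5-dimethoxyphenyl)butan-2-ol | C[C@@H](O)[C@@H](C)c1cc(OC)cc(OC)c1
F2 | step 15 | (2R,3S)-3-(2-bromo-3,5-dimethoxyphenyl)butan-2-ol | C[C@@H](O)[C@@H](C)c1cc(OC)cc(OC)c1Br
F3 | step 15 | TBS ether of F2 | C[C@@H](O[Si](C)(C)C(C)(C)C)[C@@H](C)c1cc(OC)cc(OC)c1Br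
F4 | step 15 | tert-butyl{[(2R,3S)-3-(3,5-dimethoxy-2-methylphenyl)butan-2-yl]oxy}dimethylsilane | C[C@@H](O[Si](C)(C)C(C)(C)C)[C@@H](C)c1cc(OC)cc(OC)c1C
F5 | step 15 | arylzinc chloride from F4 (zinc between the methoxy groups) | C[C@@H](O[Si](C)(C)C(C)(C)C)[C@@H](C)c1cc(OC)c([Zn]Cl)c(OC)c1C
F6 | step 15 | O6-methyl ether of 30 | Cc1c(OC)c(Cc2c(OC)c(C)c3c(c2OC)C(=O)O[C@H](C)[C@H]3C)c(OC)cc1[C@H](C)[C@@H](C)O[Si](C)(C)C(C)(C)C
F7 | step 15 | O6-methyl ether of 32 | Cc1c(OC)c(Cc2c(OC)c(C)c3c(c2OC)C(=O)O[C@H](C)[C@H]3C)c(OC)c(C=O)c1[C@H](C)[C@@H](C)O[Si](C)(C)C(C)(C)C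
F8 | step 17 | tetraphenol silyl ether | Cc1c(O)c(Cc2c(O)c(C)c3c(c2O)C(=O)O[C@H](C)[C@H]3C)c(O)cc1[C@H](C)[C@@H](C)O[Si](C)(C)C(C)(C)C
F9 | step 17 | pentaol (tetraphenol with free C3 hydroxyl) | Cc1c(O)c(Cc2c(O)c(C)c3c(c2O)C(=O)O[C@H](C)[C@H]3C)c(O)cc1[C@H](C)[C@@H](C)O
F10 | step 9 | racemic threo-3-[3,5-dimethoxy-4-(methoxymethyl)phenyl]butan-2-ol | C[C@@H](O)[C@@H](C)c1cc(OC)c(COC)c(OC)c1.C[C@H](O)[C@H](C)c1cc(OC)c(COC)c(OC)c1
F11 | step 9 | (2R,3S)-3-[3,5-dimethoxy-4-(methoxymethyl)phenyl]butan-2-yl acetate | CC(=O)O[C@H](C)[C@@H](C)c1cc(OC)c(COC)c(OC)c1
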